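Readings and results are calculated with made-up constants, and the scatter is random.

If I halve both charges and keep the hours, I want to know how much Z I get, so I start from the symmetric case: one step of L with Q, charged equally.

| flask | L | Q | Z | time |
|---|---|---|---|---|
| Tuesday's | 0.0800 M | 0.0800 M |  |  |
| Wednesday's | 0.0800 M | 0.0800 M | 0.0400 M |  |
| Thursday's | 0.0400 M | 0.0400 M |  | 4.1 h |

| run | time / h | [Z] / M |
|---|---|---|
| Tuesday's run | 0.59 | 0.00898 |
| Tuesday's run | 1.2 | 0.01565 |
| Tuesday's run | 1.8 | 0.02049 |
| Tuesday's run | 2.3 | 0.02193 |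
| Tuesday's run | 2.9 | 0.02375 |
| Tuesday's run | 3.5 | 0.02450 |
| Tuesday's run | 4.1 | 0.02573 |
| Wednesday's run | 0.59 | 0.04950 |
| Wednesday's run | 1.2 | 0.05229 |
| Wednesday's run | 1.8 | 0.05337 |
| Wednesday's run | 2.3 | 0.05337 |
| Wednesday's run | 2.9 | 0.05343 |
| Wednesday's run | 3.5 | 0.05323 |
| Wednesday's run | 4.1 | 0.05292 |

(scatter of a reading: 2 × 10⁻⁴ M)

1. Z in the Thursday's run at 4.1 h, as a share of the L charged

- Overall: L + Q -> Z.
- Constant volume, constant temperature.
- "The second partner" is Q.

The first setting is time. By hand, more hours give more Z. Tuesday's flask gains 0.00898 M in its first 0.59 h but 0.00198 M in its last 1.20 h, which is less.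

The second setting is added Z. By hand, it slows a step that can run back. Wednesday's flask instead gains 0.00950 M in its first 0.59 h, slightly more than Tuesday's flask, yet by 4.1 h its gain of 0.0129 M is half of Tuesday's.

The third setting is the charge. Thursday's flask gets 590 M·s of what I call the dose, the L charged times the hours run. In a plain second-order step with equal charges, the share turned is a function of the dose. So I look up the same dose on Tuesday's flask:

time on Tuesday's flask = 590 M·s / 0.0800 M = 2.05 h

share read there, midway between two readings = 26.5%

That reading is my mark. The forecast says 19%, lower than my mark, and adds: “A higher order or Z acceleration would lower this somewhat.”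

The flask gives 22.4%, which is 4.1 percentage points below my mark and 3.4 points above the forecast. Once two percent of Tuesday's L has been made, Wednesday's flask runs at 0.023 M h⁻¹ against 0.016 M h⁻¹ for Tuesday's, a ratio of 1.4.

    L + Q → Z (2.578 M⁻¹ h⁻¹)
    Z + Q → J (6.552 M⁻¹ h⁻¹)
    L + Q + Z → 2 Z (117.4 M⁻² h⁻¹)

In Tuesday's flask the Z made comes to a quarter of the charge at 1.80 h, a dose of 518 M·s. Thursday's flask gets more dose, 590 M·s, and still stands short of a quarter, at 22.4%.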